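The rate constants are invented.

The closed vessel holds electrophile, protonated nucleophile, protic impurity and free base, and the free base has two tasks: it takes the proton from the protonated nucleophile, and it takes up the acid set free, while the protic impurity quenches it slowly.

electrophile 12 mM; protonated nucleophile 2.00 equiv; protic impurity 2.40 mM; time 10 d

    electrophile + nucleophile ⇌ acid set free + product (K1 = 0.64, k1 = 0.039 M⁻¹ min⁻¹)
    nucleophile + acid set free ⇌ protonated nucleophile, settled at all times (K2 = 6.4 × 10⁵ M⁻¹)
    acid set free + free base ⇌ salt of the base, settled at all times (K3 = 4.4 × 10⁶ M⁻¹)
    2 electrophile → homo dimer (k4 = 4.7 × 10⁻⁵ M⁻¹ min⁻¹)
    protic impurity + free base → quenched reagent (k5 = 0.24 M⁻¹ min⁻¹)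

- a species is counted by the electrophile in it: one homo dimer counts as two
- a doubled species enters its step squared and goes two at a time
- the amount of free base is what is sought; it is there from the start
- run time (flask): 10 d

1. the equivalents of free base at which the part of the electrophile that has reacted at 10 d is just 80 %

The first way is a count in fractions of the electrophile charge. Let x be the part reacted, n the free base charged, and m what remains of n once the protic impurity is counted as quenched. The homo dimer is set aside, as k4 is far smaller than k1. Each turn of step 1 uses one free nucleophile and sets free one acid, which takes one more, so

free nucleophile + free base = m − 2x

Setting this to nothing at the part wanted gives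

n = 2 × 80 % + 2.40 mM/12 mM = 1.80 equiv

This base floor, twice the part wanted plus the impurity per electrophile charged, counts neither the length of the run nor the way back of step 1.

The second way brings in the run through the clock, k1 times the charged electrophile times the run, 6.74. The way back is ignored, and free nucleophile is taken as the whole sum above, which favours the rate. Integrating dx/dτ = (1 − x)(m − 2x) up to the clock gives, for the margin s = m − 2x left at the part wanted,

s = (1 − x) · m · exp[−clock · (2 − m)]

Starting from s = 0, this gives s = 0.0216. Putting that back gives s = 0.0253. So

n = floor + s = 1.83 equiv

The two ways part by this margin, but it was reckoned with the way back ignored. With step 1 at balance at the part wanted, acid set free stands to free nucleophile as K1 times (1 − x)/x, and step 2 then asks for free nucleophile of about 0.0313 of the charge, larger than s above. So the floor falls short on the way back as well as on time, and the second way's figure remains an estimate that leaves the way back out.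

The forecast is 1.86 equiv, on the ground that “each equivalent of product then costs about two of base”.

The simulation gives 1.83 equiv, which is 0.0300 equiv above the base floor. In this flask the half-life of free base by the quench, 2.0 d at 0.760 d, is shorter than the run, while the half-life of the protic impurity by the same step grows from 0.90 d at 0.760 d to 17 d at 10.0 d, longer than the run. At 10.0 d, 0.527 % of the charged free base is still free.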